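The earlier runs and the new flask were generated by integration from invented constants.

- At 55 °C, green stops with 42.5% of complex with one exchanged against 16.7% in red, and green was charged with more incoming ligand.

| flask | starting complex | incoming ligand | temperature | remark | time |
|---|---|---|---|---|---|
| red | 19 mM | 3.5 mM | 55 °C | run made earlier |  |
| blue | 19 mM | 45 mM | 88 °C | run made earlier |  |
| green | 18 mM | 15.2 mM | 55 °C | run made earlier |  |
| cedar | 19 mM | 15.2 mM | 70 °C |  | 3.0 min |
| larch | 10 mM | 15.2 mM | 100 °C |  | 3.0 min |
| ash | 19 mM | 4.00 mM | 55 °C |  | 3.0 min |
| elm | 19 mM | 60.0 mM | 40 °C |  | 3.0 min |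
| alder | 19 mM | 5.00 mM | 70 °C |  | 3.0 min |

- red (time / min: complex with one exchanged / %, starting complex / %): 0.333: 14.1, 86.5; 0.500: 15.9, 83.1; 1.00: 15.8, 81.1; 2.00: 17.2, 84.4; 3.00: 16.7, 83.2; 4.00: 15.1, 84.2
- blue (time / s: complex with one exchanged / %, starting complex / %): 10.0: 26.1, 10.5; 15.0: 24.9, 7.7; 25.0: 21.9, 7.0; 30.0: 24.5, 8.7; 50.0: 22.9, 6.4
- green (time / min: complex with one exchanged / %, starting complex / %): 0.417: 39.1, 47.3; 1.00: 41.5, 40.3; 2.00: 43.4, 40.5; 3.00: 42.3, 38.9; 4.00: 42.8, 39.9

(standard deviation of a reading: 1 percentage point)

- the numbers in the tables scatter with a standard deviation of 1 percentage point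

- all flasks from highest to lowest amount of complex with one exchanged, in percent of the starting complex charged, at 3.0 min (cedar / larch / ash / elm / alder)
- the same order at 40 s (cedar / larch / ash / elm / alder)
- the amount of complex with one exchanged, in percent of the starting complex charged of the flask you put first, at 3.0 min
- the amount of complex with one exchanged, in percent of the starting complex charged of the flask you put last, at 3.0 min

- Elm is charged with 3.16 equivalents: E, the incoming ligand charged per starting complex charged, is the quantity I carry.
- First rung of the time ladder: blue, at 88 °C, is still moving at its first reading, with 10.5% of starting complex at 10.0 s against about 7.37% from 25.0 s on, so blue stops changing by about that later reading.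
- Next rung: red and green both stay level within the scatter from 1.00 min on, after green's starting complex has fallen from 47.3% at 0.417 min to about 39.9%.
- What the flat stretch means: in green, the part that is neither starting complex nor one-exchanged holds at least two exchanges, so at least 92.0% of the ligand is used. Incoming ligand is the limiting reagent there, and E sets where such a flask stops.
- My reckoning: cedar has E = 0.800, just under green's 0.844, so I put it first, at slightly under 42.5%.
- Larch, at 1.52, lies between green and blue, whose E of 2.37 holds about 23.1%, so it comes second.
- Alder (0.263) and ash (0.211) sit a little above red, in that order. Elm lies beyond blue, so I put it last, under 23.1%.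
- Last rung: elm is colder than any run and must pass ligand on through several exchanges, so I expect it higher at 40 s than at the end.
- The forecast gives cedar > larch > alder > ash > elm at 3.0 min and cedar > larch > alder > ash > elm at 40 s, with 36.5% (32% to 41%) on top and 10% (6% to 14%) lowest, on the ground that “these are equilibria, not complete conversions”, which is not my reading.
- The flasks give cedar > larch > alder > ash > elm at 3.0 min, with 40.6% and 11.6% at the ends, and cedar > larch > elm > alder > ash at 40 s, where elm holds 29.2%.

    starting complex + incoming ligand → leaving ligand + complex with one exchanged (k = 8.00 M⁻¹ s⁻¹, Ea = 40.0 kJ mol⁻¹)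
    complex with one exchanged + incoming ligand → leaving ligand + complex with two exchanged (k = 6.00 M⁻¹ s⁻¹, Ea = 45.0 kJ mol⁻¹)
    complex with two exchanged + incoming ligand → leaving ligand + complex with three exchanged (k = 7.90 M⁻¹ s⁻¹, Ea = 45.0 kJ mol⁻¹)
    complex with three exchanged + incoming ligand → leaving ligand + complex with four exchanged (k = 7.30 M⁻¹ s⁻¹, Ea = 47.0 kJ mol⁻¹)
    (constants at 70 °C)

- At 0.102 min, elm makes complex with one exchanged 2.03 times as fast as it uses it up. By 3.00 min, the first step takes ligand at 0.13 of the second step's rate, so at E = 3.16 the stock falls to 11.6%.
- The neighbour of elm with 15 mM of ligand has E = 0.789, close to cedar's 0.800, so I expect about 42.5% even at 40 °C. It gives 43.2%, with 0.264% of its ligand left at 3.00 min.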